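**Retrosynthetic overview**

1. The target is the free phenol of MOM ether 20; the quinone ring (ring C) of 20 is made last, by thermal expansion of the four-membered ring of the 4-alkynyl-4-hydroxycyclobutenone 17.
2. Compound 17 comes from dimethyl squarate 15 and the lithium acetylide 16 of (3S)-3-ethynylchroman, generated from dibromoolefin 14.
3. Compound 14 comes from (3S)-chroman-3-ylmethanol 12; the only stereocentre (chroman C3) is set by iridium-catalysed asymmetric hydrogenation of the 2H-chromene allylic alcohol 11.
4. Ring A (the tetraoxygenated arene) is bought as aldehyde 1 and re-functionalised to salicylaldehyde 6; ring B (the pyran) is closed with acrolein; ring order is A, then B, then the four-membered ring, then C.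
5. Enabling feature: in ring C the two carbonyl carbons C1/C4 and the two methoxy-bearing carbons C2/C3 form one contiguous, symmetric C4 unit (the ring of dimethyl squarate), while C5 (bonded to chroman C3) and C6–H are the two carbons of a terminal alkyne; the tertiary OH on the sp3 ring carbon of 17 steers the ring opening and becomes the C6 hydrogen.

Key step: step 10

Assumption: in step 6 the phosphinooxazoline ligand is used as whichever enantiomer a test run shows to give the (3S)-alcohol.

**Route**

Step 1
Reactants: 1 2-hydroxy-3,4-dimethoxybenzaldehyde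
Product: 2 3,4-dimethoxy-2-(methoxymethoxy)benzaldehyde
Conditions: MOMCl, i-Pr2NEt, CH2Cl2, 0 °C to rt
Reagents that add atoms: chloromethyl methyl ether, COCCl
Why: O-alkylation of the phenol (Williamson-type) should install a base-stable, acid-labile MOM acetal on the oxygen that becomes the C8 hydroxyl.

Step 2
Reactants: 2 3,4-dimethoxy-2-(methoxymethoxy)benzaldehyde
Product: 4 3,4-dimethoxy-2-(methoxymethoxy)phenol, via aryl formate 3 (not isolated)
Conditions: mCPBA, NaHCO3, CH2Cl2, 0 °C to rt; then K2CO3 (cat.), MeOH, rt
Reagents that add atoms: mCPBA, OOC(=O)c1cccc(Cl)c1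
Why: Baeyer–Villiger oxidation with migration of the electron-rich aryl group should give formate 3, whose methanolysis frees a phenol next to the protected one, so the two catechol oxygens are differentiated.

Step 3
Reactants: 4 3,4-dimethoxy-2-(methoxymethoxy)phenol
Product: 6 2-hydroxy-4,5-dimethoxy-3-(methoxymethoxy)benzaldehyde, via salicyl alcohol 5 (not isolated)
Conditions: MgCl2, Et3N, (CH2O)n, MeCN, reflux
Reagents that add atoms: paraformaldehyde (reacts as formaldehyde), C=O
Why: Casnati–Skattebøl ortho-formylation, in which formaldehyde bound to the magnesium phenoxide attacks the only free ortho position and the resulting benzylic alkoxide passes hydride to a second formaldehyde, should give the salicylaldehyde regiospecifically.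

Step 4
Reactants: 6 2-hydroxy-4,5-dimethoxy-3-(methoxymethoxy)benzaldehyde; 7 acrolein
Product: 10 6,7-dimethoxy-8-(methoxymethoxy)-2H-chromene-3-carbaldehyde, via oxa-Michael adduct 8 (not isolated), via aldol adduct 9 (not isolated)
Conditions: K2CO3, 1,4-dioxane, reflux
Reagents that add atoms: none
Why: Domino oxa-Michael addition and intramolecular aldol condensation, the standard route from salicylaldehydes to 2H-chromene-3-carbaldehydes, should close ring B and place the one-carbon handle on C3.

Step 5
Reactants: 10 6,7-dimethoxy-8-(methoxymethoxy)-2H-chromene-3-carbaldehyde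
Product: 11 [6,7-dimethoxy-8-(methoxymethoxy)-2H-chromen-3-yl]methanol
Conditions: NaBH4, CeCl3·7H2O, MeOH, 0 °C
Reagents that add atoms: none
Why: Luche reduction should reduce the enal 1,2-selectively to the allylic alcohol without touching the styrene-type double bond.

Step 6
Reactants: 11 [6,7-dimethoxy-8-(methoxymethoxy)-2H-chromen-3-yl]methanol
Product: 12 [(3S)-6,7-dimethoxy-8-(methoxymethoxy)chroman-3-yl]methanol
Conditions: H2 (50 bar), [Ir(cod)(L)][B(C6H3-3,5-(CF3)2)4] (1 mol %; L = the appropriate enantiomer of 4-tert-butyl-2-[2-(diphenylphosphino)phenyl]-4,5-dihydrooxazole), CH2Cl2, rt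
Reagents that add atoms: none
Why: Iridium P,N-catalysed asymmetric hydrogenation of a trisubstituted allylic alcohol of the (E)-2-alkylcinnamyl alcohol type should deliver H2 to one face under control of the chiral ligand and so set C3 as S, without hydrogenolysis of the aryl or allylic ethers.

Step 7
Reactants: 12 [(3S)-6,7-dimethoxy-8-(methoxymethoxy)chroman-3-yl]methanol
Product: 13 (3R)-6,7-dimethoxy-8-(methoxymethoxy)chromane-3-carbaldehyde
Conditions: Dess–Martin periodinane, NaHCO3, CH2Cl2, 0 °C to rt; used crude at once
Reagents that add atoms: none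
Why: Dess–Martin oxidation under buffered, non-basic conditions should stop at the aldehyde without enolisation or retro-oxa-Michael opening, so the centre is kept (the descriptor changes to R only through the priority change).

Step 8
Reactants: 13 (3R)-6,7-dimethoxy-8-(methoxymethoxy)chromane-3-carbaldehyde
Product: 14 (3S)-3-(2,2-dibromoethenyl)-6,7-dimethoxy-8-(methoxymethoxy)chroman
Conditions: CBr4, PPh3, 2,6-lutidine, CH2Cl2, 0 °C
Reagents that add atoms: carbon tetrabromide, BrC(Br)(Br)Br
Why: Corey–Fuchs dibromoolefination is a Wittig reaction with the weakly basic ylide Ph3P=CBr2, so the α-stereocentre should survive, and lutidine protects the MOM acetal from traces of HBr.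

Step 9
Reactants: 14 (3S)-3-(2,2-dibromoethenyl)-6,7-dimethoxy-8-(methoxymethoxy)chroman; 15 dimethyl squarate (3,4-dimethoxycyclobut-3-ene-1,2-dione)
Product: 17 4-{[(3S)-6,7-dimethoxy-8-(methoxymethoxy)chroman-3-yl]ethynyl}-4-hydroxy-2,3-dimethoxycyclobut-2-en-1-one (both carbinol epimers), via lithium acetylide 16 (not isolated)
Conditions: n-BuLi (2.1 equiv), THF, −78 °C; cannulated into 15 (1.2 equiv), THF, −78 °C; aq NH4Cl, −78 °C
Reagents that add atoms: none
Why: The second stage of the Corey–Fuchs sequence (Li–Br exchange, Fritsch–Buttenberg–Wiechell 1,2-shift, deprotonation) should give the acetylide, which adds 1,2 to one carbonyl of the symmetric squarate (inverse addition prevents double addition); the new carbinol centre forms as both epimers, which does not matter because step 10 erases it.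

Step 10
Reactants: 17 4-{[(3S)-6,7-dimethoxy-8-(methoxymethoxy)chroman-3-yl]ethynyl}-4-hydroxy-2,3-dimethoxycyclobut-2-en-1-one
Product: 20 5-[(3S)-6,7-dimethoxy-8-(methoxymethoxy)chroman-3-yl]-2,3-dimethoxycyclohexa-2,5-diene-1,4-dione, via enynylketene 18 (not isolated), via aryl diradical 19 (not isolated)
Conditions: degassed toluene (0.01 M), 110 °C
Reagents that add atoms: none
Why: Heating opens the cyclobutenone by 4π-electrocyclic cleavage of the C1–C4 bond with the C4 hydroxyl rotating outward, so the alkynyl group of ketene 18 lies cis to the ketene; the ketene carbon then bonds to the distal alkyne carbon (the one carrying the chroman) to give the aromatic diradical 19, and transfer of the hydroxyl hydrogen to the σ-radical carbon gives the quinone, the four-membered ring having grown by the two alkyne carbons. The closest known reaction type is the Moore rearrangement of 4-alkynyl-4-hydroxycyclobutenones derived from squaric esters, which gives 5-alkyl-2,3-dimethoxy-1,4-benzoquinones when the alkyne carries an sp3 substituent. The one ring formed (ring C) closes in a six-membered, endo-type mode by C–C bond formation between the ketene carbon and the remote alkyne carbon. No stereocentre is created: the carbinol centre of 17 is erased, and chroman C3 is a spectator because it is neither a radical site nor exposed to base. The step needs six- over five-membered closure (quinone versus 2-alkylidenecyclopentene-1,3-dione); this is secured by the non-radical-stabilising secondary alkyl group on the alkyne terminus and by the free hydroxyl as internal hydrogen donor, while dilution and degassing should suppress intermolecular hydrogen abstraction.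

Step 11
Reactants: 20 5-[(3S)-6,7-dimethoxy-8-(methoxymethoxy)chroman-3-yl]-2,3-dimethoxycyclohexa-2,5-diene-1,4-dione
Product: 21 5-[(3S)-8-hydroxy-6,7-dimethoxychroman-3-yl]-2,3-dimethoxycyclohexa-2,5-diene-1,4-dione
Conditions: TsOH·H2O (cat.), MeOH/CH2Cl2, 40 °C
Reagents that add atoms: none
Why: Acid-catalysed acetal exchange of the aryl MOM ether with methanol should free the C8 phenol, while the quinone, the methyl ethers and the base-sensitive C3–H next to the quinone are not affected by a catalytic, non-nucleophilic acid.

**Compound list**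

1 | 2-hydroxy-3,4-dimethoxybenzaldehyde | O=Cc1ccc(OC)c(OC)c1O | starting material
2 | 3,4-dimethoxy-2-(methoxymethoxy)benzaldehyde | O=Cc1ccc(OC)c(OC)c1OCOC | intermediate
3 | 3,4-dimethoxy-2-(methoxymethoxy)phenyl formate | O=COc1ccc(OC)c(OC)c1OCOC | intermediate
4 | 3,4-dimethoxy-2-(methoxymethoxy)phenol | Oc1ccc(OC)c(OC)c1OCOC | intermediate
5 | 2-(hydroxymethyl)-4,5-dimethoxy-6-(methoxymethoxy)phenol | OCc1cc(OC)c(OC)c(OCOC)c1O | intermediate
6 | 2-hydroxy-4,5-dimethoxy-3-(methoxymethoxy)benzaldehyde | O=Cc1cc(OC)c(OC)c(OCOC)c1O | intermediate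
7 | acrolein | C=CC=O | starting material
8 | 4,5-dimethoxy-3-(methoxymethoxy)-2-(3-oxopropoxy)benzaldehyde | O=CCCOc1c(C=O)cc(OC)c(OC)c1OCOC | intermediate
9 | 4-hydroxy-6,7-dimethoxy-8-(methoxymethoxy)chromane-3-carbaldehyde (diastereomer mixture) | O=CC1COc2c(OCOC)c(OC)c(OC)cc2C1O | intermediate
10 | 6,7-dimethoxy-8-(methoxymethoxy)-2H-chromene-3-carbaldehyde | O=CC1=Cc2cc(OC)c(OC)c(OCOC)c2OC1 | intermediate
11 | [6,7-dimethoxy-8-(methoxymethoxy)-2H-chromen-3-yl]methanol | OCC1=Cc2cc(OC)c(OC)c(OCOC)c2OC1 | intermediate
12 | [(3S)-6,7-dimethoxy-8-(methoxymethoxy)chroman-3-yl]methanol | OC[C@H]1COc2c(OCOC)c(OC)c(OC)cc2C1 | intermediate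
13 | (3R)-6,7-dimethoxy-8-(methoxymethoxy)chromane-3-carbaldehyde | O=C[C@H]1COc2c(OCOC)c(OC)c(OC)cc2C1 | intermediate
14 | (3S)-3-(2,2-dibromoethenyl)-6,7-dimethoxy-8-(methoxymethoxy)chroman | BrC(Br)=C[C@H]1COc2c(OCOC)c(OC)c(OC)cc2C1 | intermediate
15 | dimethyl squarate (3,4-dimethoxycyclobut-3-ene-1,2-dione) | COC1=C(OC)C(=O)C1=O | starting material
16 | lithium acetylide of (3S)-3-ethynyl-6,7-dimethoxy-8-(methoxymethoxy)chroman | [Li]C#C[C@H]1COc2c(OCOC)c(OC)c(OC)cc2C1 | intermediate
17 | 4-{[(3S)-6,7-dimethoxy-8-(methoxymethoxy)chroman-3-yl]ethynyl}-4-hydroxy-2,3-dimethoxycyclobut-2-en-1-one (both carbinol epimers) | COC1=C(OC)C(O)(C#C[C@H]2COc3c(OCOC)c(OC)c(OC)cc3C2)C1=O | intermediate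
18 | (3Z)-6-[(3S)-6,7-dimethoxy-8-(methoxymethoxy)chroman-3-yl]-4-hydroxy-2,3-dimethoxyhexa-1,3-dien-5-yn-1-one (enynylketene) | O=C=C(OC)/C(OC)=C(/O)C#C[C@H]1COc2c(OCOC)c(OC)c(OC)cc2C1 | intermediate
19 | aromatic diradical: phenoxyl oxygen radical plus σ-radical at the ring carbon between the C–OH carbon and the chroman-bearing carbon | COc1c(OC)c(O)[c]c([C@H]2COc3c(OCOC)c(OC)c(OC)cc3C2)c1[O] | intermediate
20 | 5-[(3S)-6,7-dimethoxy-8-(methoxymethoxy)chroman-3-yl]-2,3-dimethoxycyclohexa-2,5-diene-1,4-dione | COC1=C(OC)C(=O)C([C@H]2COc3c(OCOC)c(OC)c(OC)cc3C2)=CC1=O | intermediate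
21 | 5-[(3S)-8-hydroxy-6,7-dimethoxychroman-3-yl]-2,3-dimethoxycyclohexa-2,5-diene-1,4-dione | COC1=C(OC)C(=O)C([C@H]2COc3c(cc(OC)c(OC)c3O)C2)=CC1=O | target

**Step count and risks**

Total step count: 11. Longest linear sequence: 11 steps (1 to 21); compounds 7 and 15 are bought and enter in steps 4 and 9.

Steps most likely to fail:

Step 6. Facial discrimination in the delivery of H2 to the trisubstituted alkene may be insufficient, or the acidic iridium hydride may cleave the MOM acetal. The fallback sets out from 10 and comes back at 12. Pinnick oxidation of 10 (NaClO2, NaH2PO4, 2-methyl-2-butene, t-BuOH/H2O) should give 6,7-dimethoxy-8-(methoxymethoxy)-2H-chromene-3-carboxylic acid F1. Carboxylate-directed hydrogenation with Ru(OAc)2[(S)-BINAP] or its enantiomer (H2, MeOH), whichever gives the 3R acid, should give (3R)-6,7-dimethoxy-8-(methoxymethoxy)chromane-3-carboxylic acid F2, which can be enriched by recrystallisation if needed. Reduction with BH3·SMe2 in THF, which does not epimerise the α-centre, should return alcohol 12.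

Step 10. The ketene ring closure may divert to the five-membered mode, or the diradical may abstract hydrogen intermolecularly. The fallback sets out from 17 and comes back at 20, replacing the diradical pathway by a closed-shell electrocyclisation that is still a four-to-six ring expansion. Semihydrogenation of 17 (H2, Lindlar catalyst: Pd on CaCO3 poisoned by Pb(OAc)2, quinoline, EtOAc) should give 4-hydroxy-2,3-dimethoxy-4-{(Z)-2-[(3S)-6,7-dimethoxy-8-(methoxymethoxy)chroman-3-yl]ethenyl}cyclobut-2-en-1-one F3. Thermolysis of this 4-alkenyl-4-hydroxycyclobutenone (toluene, 110 °C; ring opening to the dienylketene, 6π-electrocyclisation, tautomerisation) should give 5-[(3S)-6,7-dimethoxy-8-(methoxymethoxy)chroman-3-yl]-2,3-dimethoxybenzene-1,4-diol F4. Oxidation of the hydroquinone with Ag2O in Et2O should give 20.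

Step 11. Acetal cleavage in the presence of the quinone may be accompanied by conjugate addition of methanol at the free C6 position or by redox exchange between the liberated phenol and the quinone. The fallback sets out from 14 and comes back at 21, moving the deprotection ahead of the ring expansion. Treatment of 14 with TsOH·H2O in MeOH at 40 °C should give (3S)-3-(2,2-dibromoethenyl)-6,7-dimethoxychroman-8-ol F5. n-BuLi (3.1 equiv, THF, −78 °C; the extra equivalent forms the lithium phenoxide), addition to 15 and NH4Cl quench should give 4-hydroxy-4-{[(3S)-8-hydroxy-6,7-dimethoxychroman-3-yl]ethynyl}-2,3-dimethoxycyclobut-2-en-1-one F6. Thermolysis of this compound under the conditions of step 10 should give 21 directly.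

**Further compounds**

F1 | step 6 | 6,7-dimethoxy-8-(methoxymethoxy)-2H-chromene-3-carboxylic acid | OC(=O)C1=Cc2cc(OC)c(OC)c(OCOC)c2OC1
F2 | step 6 | (3R)-6,7-dimethoxy-8-(methoxymethoxy)chromane-3-carboxylic acid | OC(=O)[C@H]1COc2c(OCOC)c(OC)c(OC)cc2C1
F3 | step 10 | 4-hydroxy-2,3-dimethoxy-4-{(Z)-2-[(3S)-6,7-dimethoxy-8-(methoxymethoxy)chroman-3-yl]ethenyl}cyclobut-2-en-1-one (both carbinol epimers) | COC1=C(OC)C(O)(/C=C\[C@H]2COc3c(OCOC)c(OC)c(OC)cc3C2)C1=O
F4 | step 10 | 5-[(3S)-6,7-dimethoxy-8-(methoxymethoxy)chroman-3-yl]-2,3-dimethoxybenzene-1,4-diol | COc1c(OC)c(O)c([C@H]2COc3c(OCOC)c(OC)c(OC)cc3C2)cc1O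
F5 | step 11 | (3S)-3-(2,2-dibromoethenyl)-6,7-dimethoxychroman-8-ol | BrC(Br)=C[C@H]1COc2c(O)c(OC)c(OC)cc2C1
F6 | step 11 | 4-hydroxy-4-{[(3S)-8-hydroxy-6,7-dimethoxychroman-3-yl]ethynyl}-2,3-dimethoxycyclobut-2-en-1-one (both carbinol epimers) | COC1=C(OC)C(O)(C#C[C@H]2COc3c(O)c(OC)c(OC)cc3C2)C1=O
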